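The target is disconnected in the methoxy-bearing ring B, numbered from the bridge carbon C1 (C2–O, C3–butyryl, C4–OH, C5–CH3, C6–OCH3): the C3–acyl bond and the C4–O bond are cut together. One operation forms both: fluoride unmasks a C3≡C4 aryne and butanoate inserts across it, oxygen ending on C4 and the acyl carbon on C3, steered by the C2 benzyloxy group. The precursor is the fully benzylated diarylmethane that already carries the ring A pentanoyl group, with trimethylsilyl on C3 and triflate on C4 of ring B. It is assembled by a late Friedel–Crafts union, so that no organolithium reagent meets a ketone.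

Key step: step 10

Assumption: 2,4-dihydroxy-6-methoxybenzaldehyde is treated as a purchasable building block; the target has no stereocentre.

Step 1
Reactants: 1 2,4-dihydroxy-6-methoxybenzaldehyde
Product: 2 4-(benzyloxy)-2-hydroxy-6-methoxybenzaldehyde
Conditions: BnBr (1.05 equiv), K2CO3, acetone, 40 °C
Reagents that add atoms: benzyl bromide, BrCc1ccccc1
Why: Williamson etherification should be selective for the 4-hydroxyl, which is the more acidic one and is not held in the hydrogen bond to the aldehyde that deactivates the 2-hydroxyl.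

Step 2
Reactants: 2 4-(benzyloxy)-2-hydroxy-6-methoxybenzaldehyde
Product: 3 4-(benzyloxy)-2-hydroxy-3-iodo-6-methoxybenzaldehyde
Conditions: NIS (1.0 equiv), MeCN, 0 °C → rt
Reagents that add atoms: N-iodosuccinimide, O=C1CCC(=O)N1I
Why: Electrophilic aromatic iodination of the chelated salicylaldehyde should go to C3, ortho to the hydroxyl and para to the methoxy group, the usual site of halogenation in 2-hydroxy-4,6-dialkoxyaryl carbonyl compounds.

Step 3
Reactants: 3 4-(benzyloxy)-2-hydroxy-3-iodo-6-methoxybenzaldehyde
Product: 5 5-(benzyloxy)-6-iodo-3-methoxy-2-methylphenol, via aryl ethyl carbonate 4 (not isolated)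
Conditions: ClCO2Et, Et3N, THF, 0 °C; then NaBH4, H2O, 0 °C → rt
Reagents that add atoms: ethyl chloroformate, CCOC(=O)Cl (its atoms stay only in intermediate 4 and are lost again before 5)
Why: Reductive deoxygenation of a salicylaldehyde: borohydride reduces the aldehyde, the ethoxycarbonyl group shifts to the benzylic oxygen and leaves to give an ortho-quinone methide that is reduced at once to the ortho-cresol, while aryl iodide and benzyl ether are inert.

Step 4
Reactants: 5 5-(benzyloxy)-6-iodo-3-methoxy-2-methylphenol
Product: 6 2-(benzyloxy)-4-hydroxy-3-iodo-6-methoxy-5-methylbenzaldehyde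
Conditions: POCl3, DMF, 0 → 40 °C; then aq. NaOAc
Reagents that add atoms: N,N-dimethylformamide, CN(C)C=O; water, O
Why: Vilsmeier–Haack formylation can only occur at the single remaining ring C–H, which is para to the free hydroxyl and flanked by two alkoxy groups, the site that 3,5-dialkoxyphenols prefer in any case.

Step 5
Reactants: 6 2-(benzyloxy)-4-hydroxy-3-iodo-6-methoxy-5-methylbenzaldehyde
Product: 7 3-(benzyloxy)-4-(hydroxymethyl)-2-iodo-5-methoxy-6-methylphenol
Conditions: NaBH4, THF/EtOH, 0 °C; neutral work-up, used directly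
Reagents that add atoms: none
Why: Borohydride reduction of the aldehyde to the benzylic alcohol should leave iodide and ethers untouched; the electron-rich para-hydroxybenzyl alcohol is kept neutral and carried on without storage.

Step 6
Reactants: 7 3-(benzyloxy)-4-(hydroxymethyl)-2-iodo-5-methoxy-6-methylphenol
Product: 11 3-(benzyloxy)-4-(hydroxymethyl)-5-methoxy-6-methyl-2-(trimethylsilyl)phenyl trifluoromethanesulfonate, via bis(trimethylsilyl) ether 8 (not isolated), via C-silylated lithium phenoxide 9 (not isolated), via O-silylated aryl triflate 10 (not isolated)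
Conditions: HMDS, THF, 60 °C, evaporate; n-BuLi, THF, −78 °C; Tf2O, −78 °C; then AcOH/THF/H2O, rt
Reagents that add atoms: hexamethyldisilazane, C[Si](C)(C)N[Si](C)(C)C; trifluoromethanesulfonic anhydride, O=S(=O)(OS(=O)(=O)C(F)(F)F)C(F)(F)F
Why: O-Silylation followed by iodine–lithium exchange triggers a retro-Brook 1,3-shift of silicon from oxygen to the ortho carbon and the hindered phenoxide is trapped as the triflate, the exchange at −78 °C being far faster than attack on the benzyl ether and no carbonyl group being present; mild aqueous acid then frees the benzylic alcohol.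

Step 7
Reactants: 12 2,4,6-trihydroxytoluene; 13 pentanoyl chloride
Product: 14 1-(2,4,6-trihydroxy-3-methylphenyl)pentan-1-one
Conditions: AlCl3, PhNO2, 60 °C; then ice/aq. HCl
Reagents that add atoms: none
Why: Friedel–Crafts C-acylation of the symmetric phloroglucinol should give one regioisomer, because both free ring positions are equivalent and the first acyl group deactivates the ring toward a second.

Step 8
Reactants: 14 1-(2,4,6-trihydroxy-3-methylphenyl)pentan-1-one
Product: 15 1-[2,4,6-tris(benzyloxy)-3-methylphenyl]pentan-1-one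
Conditions: BnBr (3.6 equiv), K2CO3, DMF, 60 °C
Reagents that add atoms: benzyl bromide, BrCc1ccccc1
Why: Williamson O-benzylation with carbonate in DMF favours O- over C-alkylation and, with excess halide and heat, should also cap the two hydrogen-bonded hydroxyls beside the ketone, leaving one ring C–H between two benzyloxy groups.

Step 9
Reactants: 15 1-[2,4,6-tris(benzyloxy)-3-methylphenyl]pentan-1-one; 11 3-(benzyloxy)-4-(hydroxymethyl)-5-methoxy-6-methyl-2-(trimethylsilyl)phenyl trifluoromethanesulfonate
Product: 16 3-(benzyloxy)-5-methoxy-6-methyl-4-{[2,4,6-tris(benzyloxy)-3-methyl-5-pentanoylphenyl]methyl}-2-(trimethylsilyl)phenyl trifluoromethanesulfonate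
Conditions: TsOH·H2O (10 mol %), CH2Cl2/HFIP (9:1), 0 °C → rt; 15 in slight excess, 11 added slowly
Reagents that add atoms: none
Why: Brønsted acid-catalysed Friedel–Crafts benzylation: the alcohol ionises to a cation stabilised by two ortho alkoxy groups and is captured by the only ring C–H of 15, a position activated by three benzyloxy groups and meta to the twisted ketone, while the fully substituted ring of 11 cannot condense with itself.

Step 10
Reactants: 16 3-(benzyloxy)-5-methoxy-6-methyl-4-{[2,4,6-tris(benzyloxy)-3-methyl-5-pentanoylphenyl]methyl}-2-(trimethylsilyl)phenyl trifluoromethanesulfonate; 17 butanoic acid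
Product: 18 1-[2,4,6-tris(benzyloxy)-3-{[2-(benzyloxy)-3-butanoyl-4-hydroxy-6-methoxy-5-methylphenyl]methyl}-5-methylphenyl]pentan-1-one
Conditions: CsF (4 equiv), 17 (1.2 equiv), THF, 125 °C, sealed tube
Reagents that add atoms: none
Why: Fluoride attacks silicon and triflate leaves, giving the aryne across C3–C4 of ring B; caesium butanoate formed in the flask adds through oxygen to C4, and the C3 aryl anion then attacks the ester carbonyl through a four-membered transition state, so that the acyl group moves from oxygen to carbon and an ortho-acyl phenoxide results. This is the known fluoride-induced insertion of arynes into the C–O bond of carboxylic acids to give ortho-hydroxyaryl ketones, in effect an anionic Fries-type acyl shift. No ring is closed and no stereocentre is formed. The selectivity needed is the site of attack on the unsymmetrical aryne: the inductively withdrawing benzyloxy group on C2 distorts the triple bond and stabilises negative charge on C3, so the nucleophile should enter at the remote C4 beside the methyl group. Protonation of the aryl anion before acyl transfer, which would give only the aryl ester, is held back by using little more than one equivalent of acid with excess CsF in hot THF. Neither the ring A ketone nor the acid-labile diarylmethane bridge is exposed to a Lewis acid.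

Step 11
Reactants: 18 1-[2,4,6-tris(benzyloxy)-3-{[2-(benzyloxy)-3-butanoyl-4-hydroxy-6-methoxy-5-methylphenyl]methyl}-5-methylphenyl]pentan-1-one
Product: 19 1-[3-[(3-butanoyl-2,4-dihydroxy-6-methoxy-5-methylphenyl)methyl]-2,4,6-trihydroxy-5-methylphenyl]pentan-1-one
Conditions: H2 (1 atm), Pd/C, EtOAc/MeOH, rt
Reagents that add atoms: none
Why: Catalytic hydrogenolysis should cleave the four O-benzyl groups under neutral conditions and leave the two hydrogen-bonded aryl ketones, the methyl ether and the diarylmethane bridge intact.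

Compound list
1 | 2,4-dihydroxy-6-methoxybenzaldehyde | O=Cc1c(O)cc(O)cc1OC | starting material
2 | 4-(benzyloxy)-2-hydroxy-6-methoxybenzaldehyde | O=Cc1c(O)cc(OCc2ccccc2)cc1OC | intermediate
3 | 4-(benzyloxy)-2-hydroxy-3-iodo-6-methoxybenzaldehyde | O=Cc1c(O)c(I)c(OCc2ccccc2)cc1OC | intermediate
4 | 5-(benzyloxy)-2-formyl-6-iodo-3-methoxyphenyl ethyl carbonate | CCOC(=O)Oc1c(C=O)c(OC)cc(OCc2ccccc2)c1I | intermediate
5 | 5-(benzyloxy)-6-iodo-3-methoxy-2-methylphenol | Cc1c(O)c(I)c(OCc2ccccc2)cc1OC | intermediate
6 | 2-(benzyloxy)-4-hydroxy-3-iodo-6-methoxy-5-methylbenzaldehyde | O=Cc1c(OCc2ccccc2)c(I)c(O)c(C)c1OC | intermediate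
7 | 3-(benzyloxy)-4-(hydroxymethyl)-2-iodo-5-methoxy-6-methylphenol | OCc1c(OCc2ccccc2)c(I)c(O)c(C)c1OC | intermediate
8 | {[2-(benzyloxy)-3-iodo-6-methoxy-5-methyl-4-(trimethylsilyloxy)phenyl]methoxy}trimethylsilane | C[Si](C)(C)OCc1c(OCc2ccccc2)c(I)c(O[Si](C)(C)C)c(C)c1OC | intermediate
9 | lithium 3-(benzyloxy)-5-methoxy-6-methyl-2-(trimethylsilyl)-4-[(trimethylsilyloxy)methyl]phenoxide | [Li+].[O-]c1c(C)c(OC)c(CO[Si](C)(C)C)c(OCc2ccccc2)c1[Si](C)(C)C | intermediate
10 | 3-(benzyloxy)-5-methoxy-6-methyl-2-(trimethylsilyl)-4-[(trimethylsilyloxy)methyl]phenyl trifluoromethanesulfonate | C[Si](C)(C)OCc1c(OCc2ccccc2)c([Si](C)(C)C)c(OS(=O)(=O)C(F)(F)F)c(C)c1OC | intermediate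
11 | 3-(benzyloxy)-4-(hydroxymethyl)-5-methoxy-6-methyl-2-(trimethylsilyl)phenyl trifluoromethanesulfonate | OCc1c(OCc2ccccc2)c([Si](C)(C)C)c(OS(=O)(=O)C(F)(F)F)c(C)c1OC | intermediate
12 | 2,4,6-trihydroxytoluene | Cc1c(O)cc(O)cc1O | starting material
13 | pentanoyl chloride | CCCCC(=O)Cl | starting material
14 | 1-(2,4,6-trihydroxy-3-methylphenyl)pentan-1-one | CCCCC(=O)c1c(O)c(C)c(O)cc1O | intermediate
15 | 1-[2,4,6-tris(benzyloxy)-3-methylphenyl]pentan-1-one | CCCCC(=O)c1c(OCc2ccccc2)c(C)c(OCc2ccccc2)cc1OCc1ccccc1 | intermediate
16 | 3-(benzyloxy)-5-methoxy-6-methyl-4-{[2,4,6-tris(benzyloxy)-3-methyl-5-pentanoylphenyl]methyl}-2-(trimethylsilyl)phenyl trifluoromethanesulfonate | C[Si](C)(C)c1c(OCc2ccccc2)c(Cc2c(OCc3ccccc3)c(C)c(OCc3ccccc3)c(C(=O)CCCC)c2OCc2ccccc2)c(OC)c(C)c1OS(=O)(=O)C(F)(F)F | intermediate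
17 | butanoic acid | CCCC(=O)O | starting material
18 | 1-[2,4,6-tris(benzyloxy)-3-{[2-(benzyloxy)-3-butanoyl-4-hydroxy-6-methoxy-5-methylphenyl]methyl}-5-methylphenyl]pentan-1-one | CCCC(=O)c1c(OCc2ccccc2)c(Cc2c(OCc3ccccc3)c(C)c(OCc3ccccc3)c(C(=O)CCCC)c2OCc2ccccc2)c(OC)c(C)c1O | intermediate
19 | 1-[3-[(3-butanoyl-2,4-dihydroxy-6-methoxy-5-methylphenyl)methyl]-2,4,6-trihydroxy-5-methylphenyl]pentan-1-one | CCCCC(=O)c1c(O)c(C)c(O)c(Cc2c(O)c(C(=O)CCC)c(O)c(C)c2OC)c1O | target

Total step count: 11. Longest linear sequence: 9 steps (steps 1–6, then 9, 10 and 11); steps 7 and 8 form the short ring A branch.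

Steps most likely to fail

Step 10. The aryl anion may be protonated before the acyl group shifts, or the carboxylate may attack the aryne carbon beside the benzyloxy group; either would divert material from the ortho-hydroxy ketone. The fallback replaces the aryne insertion by an exchange-triggered anionic Fries rearrangement on the monomer and then joins the two free acylphloroglucinols in the classical way; it sets out from 5 and 14 and comes back at 19. Iodophenol 5 would be O-acylated with butanoyl chloride (Et3N, DMAP, CH2Cl2) to 5-(benzyloxy)-6-iodo-3-methoxy-2-methylphenyl butanoate F1. Iodine–lithium exchange (n-BuLi, THF/Et2O, −95 °C) should then move the acyl group from oxygen to the ortho carbon and give 1-[6-(benzyloxy)-2-hydroxy-4-methoxy-3-methylphenyl]butan-1-one F2. Hydrogenolysis (H2, Pd/C) would give 1-(2,6-dihydroxy-4-methoxy-3-methylphenyl)butan-1-one F3. Separately, 14 would be converted with formaldehyde and dimethylamine into the Mannich base 1-{3-[(dimethylamino)methyl]-2,4,6-trihydroxy-5-methylphenyl}pentan-1-one F4. Heating F4 with F3 in dioxane should expel dimethylamine to an ortho-quinone methide, which F3 captures at its one free ring carbon to give 19 directly.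

Step 9. Capture of the benzylic cation by the only moderately nucleophilic tris-ether 15 may be slow, so that protodesilylation of ring B or acid-induced benzyl migration competes. The fallback changes the nucleophile and the order of protection; it sets out from 14 and 11 and comes back at 16. The free triol 14, a much stronger carbon nucleophile, would be alkylated by 11 under weaker acid (PPTS, CH2Cl2, rt) to give 3-(benzyloxy)-5-methoxy-6-methyl-4-[(2,4,6-trihydroxy-3-methyl-5-pentanoylphenyl)methyl]-2-(trimethylsilyl)phenyl trifluoromethanesulfonate F5. Its three ring A hydroxyls would then be benzylated without soluble base (BnBr, Ag2O, toluene, 40 °C), conditions meant to leave the silyl triflate untouched, to give 16.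

Step 2. Iodination may occur partly at C5, para to the hydroxyl, or twice. The fallback postpones the halogenation until only one ring C–H is left; it sets out from 2 and comes back at 6. Aldehyde 2 would be deoxygenated as in step 3 (ClCO2Et, Et3N; then NaBH4), through 5-(benzyloxy)-2-formyl-3-methoxyphenyl ethyl carbonate F6, to 5-(benzyloxy)-3-methoxy-2-methylphenol F7. Vilsmeier–Haack formylation (POCl3, DMF), which prefers the position para to the hydroxyl in 3,5-dialkoxyphenols, should give 2-(benzyloxy)-4-hydroxy-6-methoxy-5-methylbenzaldehyde F8. Iodination (NIS, MeCN) of its single remaining ring C–H, ortho to the hydroxyl, would then give 6.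

Further compounds
F1 | step 10 | 5-(benzyloxy)-6-iodo-3-methoxy-2-methylphenyl butanoate | CCCC(=O)Oc1c(C)c(OC)cc(OCc2ccccc2)c1I
F2 | step 10 | 1-[6-(benzyloxy)-2-hydroxy-4-methoxy-3-methylphenyl]butan-1-one | CCCC(=O)c1c(O)c(C)c(OC)cc1OCc1ccccc1
F3 | step 10 | 1-(2,6-dihydroxy-4-methoxy-3-methylphenyl)butan-1-one | CCCC(=O)c1c(O)c(C)c(OC)cc1O
F4 | step 10 | 1-{3-[(dimethylamino)methyl]-2,4,6-trihydroxy-5-methylphenyl}pentan-1-one | CCCCC(=O)c1c(O)c(C)c(O)c(CN(C)C)c1O
F5 | step 9 | 3-(benzyloxy)-5-methoxy-6-methyl-4-[(2,4,6-trihydroxy-3-methyl-5-pentanoylphenyl)methyl]-2-(trimethylsilyl)phenyl trifluoromethanesulfonate | CCCCC(=O)c1c(O)c(C)c(O)c(Cc2c(OCc3ccccc3)c([Si](C)(C)C)c(OS(=O)(=O)C(F)(F)F)c(C)c2OC)c1O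
F6 | step 2 | 5-(benzyloxy)-2-formyl-3-methoxyphenyl ethyl carbonate | CCOC(=O)Oc1cc(OCc2ccccc2)cc(OC)c1C=O
F7 | step 2 | 5-(benzyloxy)-3-methoxy-2-methylphenol | Cc1c(O)cc(OCc2ccccc2)cc1OC
F8 | step 2 | 2-(benzyloxy)-4-hydroxy-6-methoxy-5-methylbenzaldehyde | O=Cc1c(OCc2ccccc2)cc(O)c(C)c1OC
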